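**Plan**

- The only ring is a 1,4-benzoquinone with methyl on C2, the chain on C5 (para) and hydrogen on C3 and C6. It is cut at C1–C6, C3–C4 and C4–C5: C1–C3 map onto an isopropenyl(methoxy)carbene on chromium, C4 onto carbon monoxide, C5–C6 onto the terminal alkyne of the side chain.
- The chain is cut at C1′–C(alkyne), C10′–C11′, C12′–C13′ and C14′=C15′. This leads back to farnesol, a silylacetylene, isopropenyl and allyl Grignard reagents and 2-methyl-2-butene.
- Forward: farnesyl bromide is joined to the silylacetylide and the far alkene is cut down to the C10′ aldehyde. Isopropenyl addition, epoxidation, allyl opening and cross-metathesis build C11′–C16′. Desilylation and monoacetylation give the enyne; the ring is made last and oxidised to the quinone.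
- Stereochemistry: both E-alkenes are those of farnesol. A Sharpless kinetic-resolution epoxidation with D-(−)-diisopropyl tartrate selects 10′R and sets 11′S (erythro); epoxide opening at C12′ leaves both untouched.

Key step: step 12

Remark: ring atoms are numbered C1 (carbonyl flanked by the methyl-bearing C2) to C6, chain atoms C1′ (ring-bound CH2) to C16′; the Grignard solutions 9 and 12 are taken as purchased.

**Route**

Step 1
Reactants: 1 (2E,6E)-farnesol
Product: 2 (2E,6E)-farnesyl bromide
Conditions: PBr3 (0.4 equiv), Et2O, −10 → 0 °C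
Reagents that add atoms: phosphorus tribromide, BrP(Br)Br
Why: Conversion of a primary allylic alcohol into its bromide with PBr3 (SN2 on the bromophosphite) at low temperature should proceed without allylic transposition, so both E-alkenes are carried over unchanged.

Step 2
Reactants: 2 (2E,6E)-farnesyl bromide; 3 (triisopropylsilyl)acetylene
Product: 5 triisopropyl[(4E,8E)-5,9,13-trimethyltetradeca-4,8,12-trien-1-yn-1-yl]silane, via alkynylmagnesium bromide 4 (not isolated)
Conditions: 3, EtMgBr, THF, 0 → 40 °C; then CuBr·SMe2 (5 mol %), 2, THF, 0 °C → rt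
Reagents that add atoms: none
Why: Copper-catalysed coupling of an alkynyl Grignard reagent with a primary allylic bromide should join C1′ to the alkyne at the unhindered α-carbon (SN2, 2′E retained), and the bulky silyl cap keeps the alkyne and the skipped-enyne terminus inert until step 9.

Step 3
Reactants: 5 triisopropyl[(4E,8E)-5,9,13-trimethyltetradeca-4,8,12-trien-1-yn-1-yl]silane
Product: 7 rac-triisopropyl[(4E,8E)-11-(3,3-dimethyloxiran-2-yl)-5,9-dimethylundeca-4,8-dien-1-yn-1-yl]silane, via bromohydrin 6 (not isolated)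
Conditions: NBS (1.05 equiv), THF–H2O, 0 °C; then K2CO3, MeOH, rt
Reagents that add atoms: water, O
Why: Terminal-selective bromohydrin formation in aqueous THF (Markovnikov, bromine on the secondary carbon) should pick the most exposed, most electron-rich trisubstituted alkene, the alkene next to the alkynyl group and the alkynylsilane being less nucleophilic, and carbonate then closes the epoxide by intramolecular Williamson displacement; the new stereocentre is racemic and is destroyed in step 4.

Step 4
Reactants: 7 rac-triisopropyl[(4E,8E)-11-(3,3-dimethyloxiran-2-yl)-5,9-dimethylundeca-4,8-dien-1-yn-1-yl]silane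
Product: 8 (4E,8E)-4,8-dimethyl-12-(triisopropylsilyl)dodeca-4,8-dien-11-ynal
Conditions: H5IO6 (1.2 equiv), THF–Et2O, 0 °C
Reagents that add atoms: none
Why: Periodic acid should hydrolyse the epoxide (water entering at the tertiary carbon, so the aldehyde oxygen is the former epoxide oxygen) and cleave the glycol in the same flask (Malaprade cleavage), leaving alkenes and alkynylsilane untouched.

Step 5
Reactants: 8 (4E,8E)-4,8-dimethyl-12-(triisopropylsilyl)dodeca-4,8-dien-11-ynal; 9 isopropenylmagnesium bromide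
Product: 10 rac-(6E,10E)-2,6,10-trimethyl-14-(triisopropylsilyl)tetradeca-1,6,10-trien-13-yn-3-ol
Conditions: THF, −78 → −20 °C; aq NH4Cl
Reagents that add atoms: none
Why: Grignard 1,2-addition to the unhindered aldehyde forms the C10′–C11′ bond; the new carbinol centre is formed as the racemate and is resolved in step 6.

Step 6
Reactants: 10 rac-(6E,10E)-2,6,10-trimethyl-14-(triisopropylsilyl)tetradeca-1,6,10-trien-13-yn-3-ol
Product: 11 (1R,4E,8E)-4,8-dimethyl-1-[(2S)-2-methyloxiran-2-yl]-12-(triisopropylsilyl)dodeca-4,8-dien-11-yn-1-ol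
Conditions: Ti(OiPr)4 (10 mol %), D-(−)-DIPT (15 mol %), TBHP (0.45 equiv), 4 Å MS, CH2Cl2, −20 °C
Reagents that add atoms: tert-butyl hydroperoxide, CC(C)(C)OO
Why: Sharpless kinetic-resolution epoxidation: with D-(−)-tartrate the (R)-carbinol enantiomer should be epoxidised fast and with erythro selectivity (oxygen delivered to the alkene face opposite the C9′ chain in the reactive conformer), which selects 10′R and sets 11′S, while (S)-10, which is separated, and the alkenes lacking an allylic hydroxyl are left alone.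

Step 7
Reactants: 11 (1R,4E,8E)-4,8-dimethyl-1-[(2S)-2-methyloxiran-2-yl]-12-(triisopropylsilyl)dodeca-4,8-dien-11-yn-1-ol; 12 allylmagnesium chloride
Product: 13 (5S,6R,9E,13E)-5,9,13-trimethyl-17-(triisopropylsilyl)heptadeca-1,9,13-trien-16-yne-5,6-diol
Conditions: 12 (3.5 equiv), CuI (10 mol %), THF, −40 → 0 °C; aq NH4Cl
Reagents that add atoms: none
Why: Copper-catalysed Grignard opening of the 2,2-disubstituted epoxide should occur at its unsubstituted CH2 (C12′, SN2), so no bond to C11′ is broken and 11′S is retained, the first equivalent of reagent merely deprotonating the carbinol.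

Step 8
Reactants: 13 (5S,6R,9E,13E)-5,9,13-trimethyl-17-(triisopropylsilyl)heptadeca-1,9,13-trien-16-yne-5,6-diol; 14 2-methyl-2-butene
Product: 15 (6S,7R,10E,14E)-2,6,10,14-tetramethyl-18-(triisopropylsilyl)octadeca-2,10,14-trien-17-yne-6,7-diol
Conditions: Grubbs II (5 mol %), 14 (large excess)–CH2Cl2, 40 °C, sealed tube
Reagents that add atoms: none
Why: Olefin cross-metathesis with 2-methyl-2-butene (second-generation Grubbs catalyst) should convert the monosubstituted alkene into the prenyl terminus, the trisubstituted alkenes and the hindered alkynylsilane being too encumbered to compete.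

Step 9
Reactants: 15 (6S,7R,10E,14E)-2,6,10,14-tetramethyl-18-(triisopropylsilyl)octadeca-2,10,14-trien-17-yne-6,7-diol
Product: 16 (6S,7R,10E,14E)-2,6,10,14-tetramethyloctadeca-2,10,14-trien-17-yne-6,7-diol
Conditions: TBAF (1.5 equiv), THF, 0 °C → rt
Reagents that add atoms: none
Why: Fluoride-induced protodesilylation of the alkynylsilane should free the terminal alkyne without touching the diol or the alkenes.

Step 10
Reactants: 16 (6S,7R,10E,14E)-2,6,10,14-tetramethyloctadeca-2,10,14-trien-17-yne-6,7-diol
Product: 17 (6S,7R,10E,14E)-6-hydroxy-2,6,10,14-tetramethyloctadeca-2,10,14-trien-17-yn-7-yl acetate (the 10′R-acetoxy-11′S-hydroxy side-chain enyne)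
Conditions: Ac2O (1.5 equiv), pyridine, DMAP (cat.), CH2Cl2, 0 °C → rt
Reagents that add atoms: acetic anhydride, CC(=O)OC(C)=O
Why: DMAP-catalysed acylation should distinguish the secondary C10′ hydroxyl from the tertiary C11′ hydroxyl, which does not acylate under these conditions, and breaks no bond to either stereocentre.

Step 11
Reactants: 18 2-bromopropene; 19 chromium hexacarbonyl
Product: 22 pentacarbonyl[methoxy(prop-1-en-2-yl)carbene]chromium(0), via isopropenyllithium 20 (not isolated), via lithium acylchromate 21 (not isolated)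
Conditions: 18, t-BuLi (2 equiv), Et2O, −78 °C; 19, −78 °C → rt; then Me3OBF4, CH2Cl2–H2O, 0 °C
Reagents that add atoms: trimethyloxonium tetrafluoroborate, C[O+](C)C.F[B-](F)(F)F
Why: Fischer carbene synthesis: bromine–lithium exchange, addition of the alkenyllithium to a carbonyl ligand and O-methylation of the acylchromate with Meerwein's salt should give the known alkenyl(methoxy)carbene complex.

Step 12
Reactants: 17 (6S,7R,10E,14E)-6-hydroxy-2,6,10,14-tetramethyloctadeca-2,10,14-trien-17-yn-7-yl acetate; 22 pentacarbonyl[methoxy(prop-1-en-2-yl)carbene]chromium(0)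
Product: 24 (6S,7R,10E,14E)-6-hydroxy-16-(2-hydroxy-5-methoxy-4-methylphenyl)-2,6,10,14-tetramethylhexadeca-2,10,14-trien-7-yl acetate, via arene tricarbonylchromium complex 23 (not isolated)
Conditions: 22 (1.5 equiv), THF (0.05 M, degassed), 50 °C; then air, rt
Reagents that add atoms: none
Why: Dötz benzannulation: after loss of one CO the terminal alkyne inserts into the Cr=C bond with its hydrogen-bearing carbon bonding to the carbene carbon (C1–C6), a CO ligand inserts to give a chromium-bound dienylketene (C4–C5), and ring closure between the ketene carbon and the isopropenyl CH2 (C3–C4) followed by tautomerisation gives the 4-methoxyphenol as its Cr(CO)3 complex, which air decomplexes. The closest known reaction type is the benzannulation of alkenyl(alkoxy)carbene chromium complexes with terminal alkynes and 1,4-enynes, the established entry to isoprenoid quinones. The single six-membered ring closes by 6π-electrocyclisation on the metal template (a formal [3+2+1] assembly). No stereocentre is created, and C10′ and C11′ are remote spectators. The step needs regioselective alkyne insertion, which the terminal alkyne secures because its chain-bearing carbon ends up next to the CO-derived phenol carbon, placing the chain para to the methyl. It also needs chemoselectivity, which the neutral, base-free conditions secure for the acetate, the tertiary alcohol, the trisubstituted alkenes and the doubly activated C1′ methylene.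

Step 13
Reactants: 24 (6S,7R,10E,14E)-6-hydroxy-16-(2-hydroxy-5-methoxy-4-methylphenyl)-2,6,10,14-tetramethylhexadeca-2,10,14-trien-7-yl acetate
Product: 25 chabrolobenzoquinone H, (6S,7R,10E,14E)-6-hydroxy-2,6,10,14-tetramethyl-16-(4-methyl-3,6-dioxocyclohexa-1,4-dien-1-yl)hexadeca-2,10,14-trien-7-yl acetate
Conditions: CAN (2.2 equiv), MeCN–H2O, 0 °C
Reagents that add atoms: water, O
Why: Oxidative demethylation of a 4-methoxyphenol with ceric ammonium nitrate should give the 1,4-benzoquinone within minutes (two one-electron oxidations, water adding to the methoxy-bearing carbon and methanol leaving), a time scale on which alkenes, acetate and tertiary alcohol are inert.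

**Compound list**

1 | (2E,6E)-farnesol, (2E,6E)-3,7,11-trimethyldodeca-2,6,10-trien-1-ol | CC(C)=CCC/C(C)=C/CC/C(C)=C/CO | starting material
2 | (2E,6E)-farnesyl bromide, (2E,6E)-1-bromo-3,7,11-trimethyldodeca-2,6,10-triene | CC(C)=CCC/C(C)=C/CC/C(C)=C/CBr | intermediate
3 | (triisopropylsilyl)acetylene | C#C[Si](C(C)C)(C(C)C)C(C)C | starting material
4 | [(triisopropylsilyl)ethynyl]magnesium bromide | Br[Mg]C#C[Si](C(C)C)(C(C)C)C(C)C | intermediate (not isolated)
5 | triisopropyl[(4E,8E)-5,9,13-trimethyltetradeca-4,8,12-trien-1-yn-1-yl]silane | CC(C)=CCC/C(C)=C/CC/C(C)=C/CC#C[Si](C(C)C)(C(C)C)C(C)C | intermediate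
6 | rac-(6E,10E)-3-bromo-2,6,10-trimethyl-14-(triisopropylsilyl)tetradeca-6,10-dien-13-yn-2-ol | CC(C)(O)C(Br)CC/C(C)=C/CC/C(C)=C/CC#C[Si](C(C)C)(C(C)C)C(C)C | intermediate (not isolated)
7 | rac-triisopropyl[(4E,8E)-11-(3,3-dimethyloxiran-2-yl)-5,9-dimethylundeca-4,8-dien-1-yn-1-yl]silane | CC1(C)OC1CC/C(C)=C/CC/C(C)=C/CC#C[Si](C(C)C)(C(C)C)C(C)C | intermediate
8 | (4E,8E)-4,8-dimethyl-12-(triisopropylsilyl)dodeca-4,8-dien-11-ynal | O=CCC/C(C)=C/CC/C(C)=C/CC#C[Si](C(C)C)(C(C)C)C(C)C | intermediate
9 | isopropenylmagnesium bromide | C=C(C)[Mg]Br | starting material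
10 | rac-(6E,10E)-2,6,10-trimethyl-14-(triisopropylsilyl)tetradeca-1,6,10-trien-13-yn-3-ol | C=C(C)C(O)CC/C(C)=C/CC/C(C)=C/CC#C[Si](C(C)C)(C(C)C)C(C)C | intermediate
11 | (1R,4E,8E)-4,8-dimethyl-1-[(2S)-2-methyloxiran-2-yl]-12-(triisopropylsilyl)dodeca-4,8-dien-11-yn-1-ol | O[C@H](CC/C(C)=C/CC/C(C)=C/CC#C[Si](C(C)C)(C(C)C)C(C)C)[C@@]1(C)OC1 | intermediate
12 | allylmagnesium chloride | C=CC[Mg]Cl | starting material
13 | (5S,6R,9E,13E)-5,9,13-trimethyl-17-(triisopropylsilyl)heptadeca-1,9,13-trien-16-yne-5,6-diol | O[C@H](CC/C(C)=C/CC/C(C)=C/CC#C[Si](C(C)C)(C(C)C)C(C)C)[C@@](C)(O)CCC=C | intermediate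
14 | 2-methyl-2-butene | CC=C(C)C | starting material
15 | (6S,7R,10E,14E)-2,6,10,14-tetramethyl-18-(triisopropylsilyl)octadeca-2,10,14-trien-17-yne-6,7-diol | O[C@H](CC/C(C)=C/CC/C(C)=C/CC#C[Si](C(C)C)(C(C)C)C(C)C)[C@@](C)(O)CCC=C(C)C | intermediate
16 | (6S,7R,10E,14E)-2,6,10,14-tetramethyloctadeca-2,10,14-trien-17-yne-6,7-diol | O[C@H](CC/C(C)=C/CC/C(C)=C/CC#C)[C@@](C)(O)CCC=C(C)C | intermediate
17 | (6S,7R,10E,14E)-6-hydroxy-2,6,10,14-tetramethyloctadeca-2,10,14-trien-17-yn-7-yl acetate | CC(=O)O[C@H](CC/C(C)=C/CC/C(C)=C/CC#C)[C@@](C)(O)CCC=C(C)C | intermediate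
18 | 2-bromopropene | CC(Br)=C | starting material
19 | chromium hexacarbonyl | O=C=[Cr](=C=O)(=C=O)(=C=O)(=C=O)=C=O | starting material
20 | isopropenyllithium | [Li]C(C)=C | intermediate (not isolated)
21 | lithium pentacarbonyl(2-methylprop-2-enoyl)chromate | [Li+].[O-]C(C(C)=C)=[Cr](=C=O)(=C=O)(=C=O)(=C=O)=C=O | intermediate (not isolated)
22 | pentacarbonyl[methoxy(prop-1-en-2-yl)carbene]chromium(0) | COC(C(C)=C)=[Cr](=C=O)(=C=O)(=C=O)(=C=O)=C=O | intermediate
23 | tricarbonyl(η6-arene)chromium complex of phenol 24 (SMILES written as arene plus Cr(CO)3 fragment) | CC(=O)O[C@H](CC/C(C)=C/CC/C(C)=C/Cc1cc(OC)c(C)cc1O)[C@@](C)(O)CCC=C(C)C.O=C=[Cr](=C=O)=C=O | intermediate (not isolated)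
24 | (6S,7R,10E,14E)-6-hydroxy-16-(2-hydroxy-5-methoxy-4-methylphenyl)-2,6,10,14-tetramethylhexadeca-2,10,14-trien-7-yl acetate | CC(=O)O[C@H](CC/C(C)=C/CC/C(C)=C/Cc1cc(OC)c(C)cc1O)[C@@](C)(O)CCC=C(C)C | intermediate
25 | chabrolobenzoquinone H, (6S,7R,10E,14E)-6-hydroxy-2,6,10,14-tetramethyl-16-(4-methyl-3,6-dioxocyclohexa-1,4-dien-1-yl)hexadeca-2,10,14-trien-7-yl acetate | CC(=O)O[C@H](CC/C(C)=C/CC/C(C)=C/CC1=CC(=O)C(C)=CC1=O)[C@@](C)(O)CCC=C(C)C | target

**Count and risks**

Total step count: 13. Longest linear sequence: 12 steps (steps 1–10, 12 and 13, from farnesol); step 11 is a one-step side branch.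

Steps most likely to fail:

1. Step 12 (carbene–alkyne benzannulation). The terminal alkyne may be drained by carbene-initiated oligomerisation, or CO insertion may lag behind alkyne insertion, so that little phenol forms. Fallback: the arene is brought in intact instead of being built. It sets out from bromide 2. Copper-catalysed coupling (CuI cat., THF, 0 °C) with (2,5-dimethoxy-4-methylphenyl)magnesium bromide F1, made from commercial 1-bromo-2,5-dimethoxy-4-methylbenzene and magnesium, should give the farnesyl hydroquinone dimethyl ether F2. The chain terminus is then elaborated with the reagents of steps 3–8 and 10, through bromohydrin F3, epoxide F4, aldehyde F5, racemic allylic alcohol F6, epoxy alcohol F7, allyl diol F8, prenyl diol F9 and monoacetate F10. Oxidative demethylation of F10 with CAN (MeCN–H2O, 0 °C) comes back to the route at 25.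

2. Step 8 (cross-metathesis). The ruthenium alkylidene may engage the alkynylsilane (enyne metathesis), stall at the crotyl stage, or isomerise the terminal alkene. Fallback: the prenyl unit is introduced already formed. It sets out from epoxy alcohol 11. Opening at C12′ with [1-(benzenesulfonyl)-3-methylbut-2-en-1-yl]lithium F11 (prenyl phenyl sulfone, n-BuLi, THF–DMPU, −78 → 0 °C, one extra equivalent of base for the hydroxyl) should give the hydroxy sulfone F12 as a mixture of sulfone epimers. Palladium-catalysed reductive desulfonylation (PdCl2(dppp), LiBHEt3, THF, 0 °C), which delivers hydride to the less substituted allyl terminus and keeps the trisubstituted alkene in place, comes back to the route at 15 and bypasses 13.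

3. Step 6 (kinetic resolution). The rate difference between the enantiomers may be too small at useful conversion, or titanium alkoxides may open the 2,2-disubstituted epoxy alcohol, so that enantiomeric purity or mass is lost. Fallback: absolute and relative configuration are set in separate, non-resolving steps. It sets out from racemic 10. Dess–Martin oxidation should give the enone F13. Corey–Bakshi–Shibata reduction ((S)-Me-CBS, catecholborane, toluene, −78 °C, isopropenyl acting as the large group) should give the (R)-allylic alcohol F14. Hydroxyl-directed epoxidation with VO(acac)2/TBHP, which favours the erythro isomer for 2-substituted allylic alcohols, comes back to the route at 11.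

Further compounds
F1 | step 12 | (2,5-dimethoxy-4-methylphenyl)magnesium bromide | COc1cc([Mg]Br)c(OC)cc1C
F2 | step 12 | 1,4-dimethoxy-2-methyl-5-[(2E,6E)-3,7,11-trimethyldodeca-2,6,10-trien-1-yl]benzene | CC(C)=CCC/C(C)=C/CC/C(C)=C/Cc1cc(OC)c(C)cc1OC
F3 | step 12 | rac-(6E,10E)-3-bromo-12-(2,5-dimethoxy-4-methylphenyl)-2,6,10-trimethyldodeca-6,10-dien-2-ol | CC(C)(O)C(Br)CC/C(C)=C/CC/C(C)=C/Cc1cc(OC)c(C)cc1OC
F4 | step 12 | rac-2-[(3E,7E)-9-(2,5-dimethoxy-4-methylphenyl)-3,7-dimethylnona-3,7-dien-1-yl]-3,3-dimethyloxirane | CC1(C)OC1CC/C(C)=C/CC/C(C)=C/Cc1cc(OC)c(C)cc1OC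
F5 | step 12 | (4E,8E)-10-(2,5-dimethoxy-4-methylphenyl)-4,8-dimethyldeca-4,8-dienal | O=CCC/C(C)=C/CC/C(C)=C/Cc1cc(OC)c(C)cc1OC
F6 | step 12 | rac-(6E,10E)-12-(2,5-dimethoxy-4-methylphenyl)-2,6,10-trimethyldodeca-1,6,10-trien-3-ol | C=C(C)C(O)CC/C(C)=C/CC/C(C)=C/Cc1cc(OC)c(C)cc1OC
F7 | step 12 | (1R,4E,8E)-10-(2,5-dimethoxy-4-methylphenyl)-4,8-dimethyl-1-[(2S)-2-methyloxiran-2-yl]deca-4,8-dien-1-ol | O[C@H](CC/C(C)=C/CC/C(C)=C/Cc1cc(OC)c(C)cc1OC)[C@@]1(C)OC1
F8 | step 12 | (5S,6R,9E,13E)-15-(2,5-dimethoxy-4-methylphenyl)-5,9,13-trimethylpentadeca-1,9,13-triene-5,6-diol | O[C@H](CC/C(C)=C/CC/C(C)=C/Cc1cc(OC)c(C)cc1OC)[C@@](C)(O)CCC=C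
F9 | step 12 | (6S,7R,10E,14E)-16-(2,5-dimethoxy-4-methylphenyl)-2,6,10,14-tetramethylhexadeca-2,10,14-triene-6,7-diol | O[C@H](CC/C(C)=C/CC/C(C)=C/Cc1cc(OC)c(C)cc1OC)[C@@](C)(O)CCC=C(C)C
F10 | step 12 | (6S,7R,10E,14E)-16-(2,5-dimethoxy-4-methylphenyl)-6-hydroxy-2,6,10,14-tetramethylhexadeca-2,10,14-trien-7-yl acetate | CC(=O)O[C@H](CC/C(C)=C/CC/C(C)=C/Cc1cc(OC)c(C)cc1OC)[C@@](C)(O)CCC=C(C)C
F11 | step 8 | [1-(benzenesulfonyl)-3-methylbut-2-en-1-yl]lithium | [Li]C(C=C(C)C)S(=O)(=O)c1ccccc1
F12 | step 8 | (6S,7R,10E,14E)-4-(benzenesulfonyl)-2,6,10,14-tetramethyl-18-(triisopropylsilyl)octadeca-2,10,14-trien-17-yne-6,7-diol (C4 epimers) | O[C@H](CC/C(C)=C/CC/C(C)=C/CC#C[Si](C(C)C)(C(C)C)C(C)C)[C@@](C)(O)CC(C=C(C)C)S(=O)(=O)c1ccccc1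
F13 | step 6 | (6E,10E)-2,6,10-trimethyl-14-(triisopropylsilyl)tetradeca-1,6,10-trien-13-yn-3-one | C=C(C)C(=O)CC/C(C)=C/CC/C(C)=C/CC#C[Si](C(C)C)(C(C)C)C(C)C
F14 | step 6 | (3R,6E,10E)-2,6,10-trimethyl-14-(triisopropylsilyl)tetradeca-1,6,10-trien-13-yn-3-ol | O[C@H](CC/C(C)=C/CC/C(C)=C/CC#C[Si](C(C)C)(C(C)C)C(C)C)C(C)=C
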